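Ring C is opened at O1–C2 and C3–C4. The C2–C3 unit between these bonds is the vinyl group of a ring B styrene with a free 2'-hydroxyl, and O1 and C4 belong to a ring A salicylaldehyde acetal. A chiral phosphoric acid ionises the acetal to a methoxy ortho-quinone methide and steers its [4+2] addition to the styrene. This closes ring C, sets C2 (S) and leaves C4 as a methyl ether, one oxidation below the ketone. The precursors are a diprenylated, bis-MOM phloroglucinol aldehyde dimethyl acetal with one free phenol, and 6-vinyl-2,2-dimethylchromen-7-ol. The 2'-hydroxyl is capped directly afterwards, so that it cannot bridge to C4.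

Key step: step 7

Remark: which antipode of the phosphoric acid leads to the 2S series cannot be predicted with certainty; (R)-TRIP is written, and its enantiomer is taken instead if a test reaction gives the 2R series.

Step 1
Reactants: 1 2,4,6-trihydroxybenzaldehyde; 2 1-bromo-3-methylbut-2-ene
Product: 3 2,4,6-trihydroxy-3,5-bis(3-methylbut-2-enyl)benzaldehyde
Conditions: 2 (2.2 equiv), 10% aq. KOH, 0 °C
Reagents that add atoms: none
Why: C-alkylation of an acylphloroglucinol phenoxide in water, where solvation of the phenoxide oxygens directs the allylic bromide to the two free ring carbons and the formyl group damps further alkylation, should give the 3,5-diprenyl compound after chromatographic removal of mono- and over-alkylated material.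

Step 2
Reactants: 3 2,4,6-trihydroxy-3,5-bis(3-methylbut-2-enyl)benzaldehyde
Product: 4 2-hydroxy-4,6-bis(methoxymethoxy)-3,5-bis(3-methylbut-2-enyl)benzaldehyde
Conditions: MOMCl (2.2 equiv), iPr2NEt, CH2Cl2, 0 °C to rt
Reagents that add atoms: chloromethyl methyl ether, COCCl
Why: Williamson-type O-alkylation with an amine base should cap the para hydroxyl and one ortho hydroxyl, while the last ortho hydroxyl is held in a hydrogen bond to the formyl oxygen and stays free.

Step 3
Reactants: 4 2-hydroxy-4,6-bis(methoxymethoxy)-3,5-bis(3-methylbut-2-enyl)benzaldehyde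
Product: 5 2-(dimethoxymethyl)-3,5-bis(methoxymethoxy)-4,6-bis(3-methylbut-2-enyl)phenol
Conditions: HC(OMe)3, MeOH, PPTS (5 mol%), rt; then Et3N, concentrate, use crude
Reagents that add atoms: trimethyl orthoformate, COC(OC)OC; methanol, CO
Why: Acid-catalysed acetalisation driven by the orthoformate as water scavenger should convert the electron-rich aldehyde, the weak pyridinium acid sparing MOM ethers and prenyl groups and the amine quench keeping the labile acetal from ionising during concentration.

Step 4
Reactants: 6 resorcinol; 7 3-methylbut-2-enal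
Product: 8 2,2-dimethyl-2H-chromen-7-ol
Conditions: 6 (2 equiv), pyridine, 120 °C (sealed vessel)
Reagents that add atoms: none
Why: Base-mediated chromenylation (aldol-type C-alkylation of resorcinol by the enal, loss of water to a dienone and oxa-6π electrocyclisation) should give the 2,2-dimethylchromene, the excess of resorcinol and the more accessible C4 position favouring the mono-annulated 7-hydroxy isomer.

Step 5
Reactants: 8 2,2-dimethyl-2H-chromen-7-ol
Product: 9 7-hydroxy-2,2-dimethyl-2H-chromene-6-carbaldehyde
Conditions: MgCl2, Et3N, (CH2O)n, MeCN, reflux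
Reagents that add atoms: paraformaldehyde (as formaldehyde), C=O
Why: Magnesium-mediated ortho-formylation of the phenol should deliver formaldehyde from the magnesium phenoxide to C6 and not to the C8 position squeezed between two oxygens, a second formaldehyde oxidising the benzylic alkoxide to the aldehyde without acid that could harm the chromene alkene.

Step 6
Reactants: 9 7-hydroxy-2,2-dimethyl-2H-chromene-6-carbaldehyde
Product: 10 6-ethenyl-2,2-dimethyl-2H-chromen-7-ol
Conditions: Ph3PCH3Br (2.5 equiv), KOtBu (2.5 equiv), THF, 0 °C to rt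
Reagents that add atoms: methyltriphenylphosphonium bromide, C[P+](c1ccccc1)(c1ccccc1)c1ccccc1.[Br-]
Why: Wittig methylenation with excess ylide should work as it does for salicylaldehydes, the first equivalent being spent on the phenol and the phenoxide aldehyde still reacting; the vinylphenol is to be kept cold and used promptly.

Step 7
Reactants: 5 2-(dimethoxymethyl)-3,5-bis(methoxymethoxy)-4,6-bis(3-methylbut-2-enyl)phenol; 10 6-ethenyl-2,2-dimethyl-2H-chromen-7-ol
Product: 12 (2S,4S)-2-(7-hydroxy-2,2-dimethyl-2H-chromen-6-yl)-4-methoxy-5,7-bis(methoxymethoxy)-6,8-bis(3-methylbut-2-enyl)chromane, via methoxy ortho-quinone methide 11 (not isolated)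
Conditions: 5 (1.3 equiv), (R)-TRIP [(R)-3,3'-bis(2,4,6-triisopropylphenyl)-1,1'-binaphthyl-2,2'-diyl hydrogen phosphate] (10 mol%), 4 Å MS, toluene, −40 °C; Et3N quench at −40 °C
Reagents that add atoms: none
Why: Proposed new method: the phosphoric acid protonates an acetal oxygen of 5 and methanol leaves, pushed by the ortho-hydroxyl and the MOM-oxy donors of ring A, to give the O-methyl oxocarbenium ion, that is the methoxy ortho-quinone methide 11, as an ion pair with the chiral phosphate, which at the same time hydrogen-bonds the phenol of 10; the vinyl terminus attacks the methide carbon (C3–C4) and the ring A oxygen then captures the benzylic cation, which the ortho-hydroxyl and para-ether oxygen of ring B stabilise (O1–C2). The closest known reaction types are the achiral acid-catalysed [4+2] addition of styrenes to ortho-quinone methides released from salicylaldehyde acetals and the chiral phosphoric acid catalysed cycloaddition of ortho-quinone methides from ortho-hydroxybenzyl alcohols with ortho-hydroxystyrenes; the enantioselective use of an acetal-derived methoxy quinone methide is the untested part. Ring C closes as a six-membered ring by an asynchronous inverse-electron-demand hetero-[4+2] cycloaddition (heterodiene O1=C8a–C4a=C4, dienophile C2=C3), whose second bond forms by 6-exo-trig capture of the cation by oxygen. C2 is controlled by the catalyst, since the phosphate bound to both partners shields one face of the styrene and the antipode of the acid is chosen for 2S; C4 should come out cis to the aryl group from an endo approach, but its configuration is of no consequence because C4 later becomes the carbonyl carbon. The step needs site selectivity for the terminal vinyl group over the chromene alkene, the prenyl groups and the free C8 position of the chromenol, which the unhindered, most nucleophilic terminus next to the catalyst-bound hydroxyl secures, and regioselectivity for the aryl group on C2, which the polarity of the styrene secures. The product must not ionise again at C4, where the 2'-hydroxyl could add to form a bridged ether, and for this the weak acid, the low temperature, the limited reaction time and the cold amine quench are chosen.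

Step 8
Reactants: 12 (2S,4S)-2-(7-hydroxy-2,2-dimethyl-2H-chromen-6-yl)-4-methoxy-5,7-bis(methoxymethoxy)-6,8-bis(3-methylbut-2-enyl)chromane
Product: 13 (2S,4S)-4-methoxy-5,7-bis(methoxymethoxy)-2-[7-(methoxymethoxy)-2,2-dimethyl-2H-chromen-6-yl]-6,8-bis(3-methylbut-2-enyl)chromane
Conditions: MOMCl (1.5 equiv), iPr2NEt, CH2Cl2, 0 °C to rt
Reagents that add atoms: chloromethyl methyl ether, COCCl
Why: Williamson-type O-alkylation of the only free phenol under basic, non-ionising conditions should remove the internal nucleophile that could bridge to C4 in the acidic step that follows and shield the phenol from the oxidant, with a group that leaves in the final step.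

Step 9
Reactants: 13 (2S,4S)-4-methoxy-5,7-bis(methoxymethoxy)-2-[7-(methoxymethoxy)-2,2-dimethyl-2H-chromen-6-yl]-6,8-bis(3-methylbut-2-enyl)chromane
Product: 14 (2S)-5,7-bis(methoxymethoxy)-2-[7-(methoxymethoxy)-2,2-dimethyl-2H-chromen-6-yl]-6,8-bis(3-methylbut-2-enyl)chroman-4-ol (mixture of C4 epimers)
Conditions: PPTS (0.2 equiv), THF–H2O (4:1), rt
Reagents that add atoms: water, O
Why: SN1 solvolysis should proceed under weak acid because the C4 cation is stabilised by the three oxygen donors of ring A and is captured by the large excess of water, while aryl MOM ethers, prenyl groups and the C2–O1 bond tolerate the pyridinium acid and either C4 epimer is acceptable.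

Step 10
Reactants: 14 (2S)-5,7-bis(methoxymethoxy)-2-[7-(methoxymethoxy)-2,2-dimethyl-2H-chromen-6-yl]-6,8-bis(3-methylbut-2-enyl)chroman-4-ol
Product: 15 (2S)-5,7-bis(methoxymethoxy)-2-[7-(methoxymethoxy)-2,2-dimethyl-2H-chromen-6-yl]-6,8-bis(3-methylbut-2-enyl)chroman-4-one
Conditions: Dess–Martin periodinane (1.5 equiv), pyridine, CH2Cl2, 0 °C to rt
Reagents that add atoms: none
Why: Dess–Martin oxidation of the secondary benzylic alcohol should give the flavanone, since no free phenol is left, the alkenes and MOM ethers are inert to the reagent, and pyridine buffers the acetic acid so that neither C4 ionisation nor ring opening at C2 is provoked.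

Step 11
Reactants: 15 (2S)-5,7-bis(methoxymethoxy)-2-[7-(methoxymethoxy)-2,2-dimethyl-2H-chromen-6-yl]-6,8-bis(3-methylbut-2-enyl)chroman-4-one
Product: 16 euchrenone a3, (2S)-5,7-dihydroxy-2-(7-hydroxy-2,2-dimethyl-2H-chromen-6-yl)-6,8-bis(3-methylbut-2-enyl)chroman-4-one
Conditions: 3 M aq. HCl, MeOH, 40 °C
Reagents that add atoms: none
Why: Acid-catalysed acetal exchange with methanol should remove the three aryl MOM ethers as dimethoxymethane under the mild, short treatment customary for prenylated flavanones, which avoids cyclisation of prenyl groups onto the new phenols and ring opening of the flavanone, so that the 2S centre is kept.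

Compound list
1 | 2,4,6-trihydroxybenzaldehyde | O=Cc1c(O)cc(O)cc1O | starting material
2 | 1-bromo-3-methylbut-2-ene | CC(C)=CCBr | starting material
3 | 2,4,6-trihydroxy-3,5-bis(3-methylbut-2-enyl)benzaldehyde | O=Cc1c(O)c(CC=C(C)C)c(O)c(CC=C(C)C)c1O | intermediate
4 | 2-hydroxy-4,6-bis(methoxymethoxy)-3,5-bis(3-methylbut-2-enyl)benzaldehyde | O=Cc1c(O)c(CC=C(C)C)c(OCOC)c(CC=C(C)C)c1OCOC | intermediate
5 | 2-(dimethoxymethyl)-3,5-bis(methoxymethoxy)-4,6-bis(3-methylbut-2-enyl)phenol | COC(OC)c1c(O)c(CC=C(C)C)c(OCOC)c(CC=C(C)C)c1OCOC | intermediate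
6 | resorcinol | Oc1cccc(O)c1 | starting material
7 | 3-methylbut-2-enal | CC(C)=CC=O | starting material
8 | 2,2-dimethyl-2H-chromen-7-ol | CC1(C)C=Cc2ccc(O)cc2O1 | intermediate
9 | 7-hydroxy-2,2-dimethyl-2H-chromene-6-carbaldehyde | CC1(C)C=Cc2cc(C=O)c(O)cc2O1 | intermediate
10 | 6-ethenyl-2,2-dimethyl-2H-chromen-7-ol | C=Cc1cc2c(cc1O)OC(C)(C)C=C2 | intermediate
11 | 6-(methoxymethylidene)-3,5-bis(methoxymethoxy)-2,4-bis(3-methylbut-2-enyl)cyclohexa-2,4-dien-1-one (methoxy ortho-quinone methide, exocyclic alkene geometry not defined) | COC=C1C(=O)C(CC=C(C)C)=C(OCOC)C(CC=C(C)C)=C1OCOC | intermediate (not isolated)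
12 | (2S,4S)-2-(7-hydroxy-2,2-dimethyl-2H-chromen-6-yl)-4-methoxy-5,7-bis(methoxymethoxy)-6,8-bis(3-methylbut-2-enyl)chromane (2,4-cis) | CC(C)=CCc1c(OCOC)c(CC=C(C)C)c2c(c1OCOC)[C@@H](OC)C[C@@H](c1cc3c(cc1O)OC(C)(C)C=C3)O2 | intermediate
13 | (2S,4S)-4-methoxy-5,7-bis(methoxymethoxy)-2-[7-(methoxymethoxy)-2,2-dimethyl-2H-chromen-6-yl]-6,8-bis(3-methylbut-2-enyl)chromane | CC(C)=CCc1c(OCOC)c(CC=C(C)C)c2c(c1OCOC)[C@@H](OC)C[C@@H](c1cc3c(cc1OCOC)OC(C)(C)C=C3)O2 | intermediate
14 | (2S)-5,7-bis(methoxymethoxy)-2-[7-(methoxymethoxy)-2,2-dimethyl-2H-chromen-6-yl]-6,8-bis(3-methylbut-2-enyl)chroman-4-ol (C4 epimers) | CC(C)=CCc1c(OCOC)c(CC=C(C)C)c2c(c1OCOC)C(O)C[C@@H](c1cc3c(cc1OCOC)OC(C)(C)C=C3)O2 | intermediate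
15 | (2S)-5,7-bis(methoxymethoxy)-2-[7-(methoxymethoxy)-2,2-dimethyl-2H-chromen-6-yl]-6,8-bis(3-methylbut-2-enyl)chroman-4-one | CC(C)=CCc1c(OCOC)c(CC=C(C)C)c2c(c1OCOC)C(=O)C[C@@H](c1cc3c(cc1OCOC)OC(C)(C)C=C3)O2 | intermediate
16 | euchrenone a3, (2S)-5,7-dihydroxy-2-(7-hydroxy-2,2-dimethyl-2H-chromen-6-yl)-6,8-bis(3-methylbut-2-enyl)chroman-4-one | CC(C)=CCc1c(O)c(CC=C(C)C)c2c(c1O)C(=O)C[C@@H](c1cc3c(cc1O)OC(C)(C)C=C3)O2 | target

Total step count: 11.
Longest linear sequence: 8 steps (1, 2, 3, 7, 8, 9, 10, 11); the ring B branch (steps 4, 5, 6) joins at step 7.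

Steps most likely to fail

Step 7 (proposed new method). Three things may go wrong. Facial control may be poor if the acetal ionises outside the chiral ion pair. The cycloadduct may ionise again at C4 and be trapped by the 2'-hydroxyl as a bridged ether. The vinylphenol may add to itself under acid. The fallback uses known chemistry, sets out from 10 and 5 and comes back at 15. Compound 10 is capped (MOMCl, iPr2NEt, CH2Cl2) to give 6-ethenyl-7-(methoxymethoxy)-2,2-dimethyl-2H-chromene F1. F1 and 5 are joined under achiral acid catalysis (Sc(OTf)3, 5 mol%, CH2Cl2, −20 °C), the established racemic [4+2] addition of a styrene to the ortho-quinone methide from a salicylaldehyde acetal. With no free phenol on the styrene this should give racemic 4-methoxy-5,7-bis(methoxymethoxy)-2-[7-(methoxymethoxy)-2,2-dimethyl-2H-chromen-6-yl]-6,8-bis(3-methylbut-2-enyl)chromane F2. Solvolysis as in step 9 should give racemic 5,7-bis(methoxymethoxy)-2-[7-(methoxymethoxy)-2,2-dimethyl-2H-chromen-6-yl]-6,8-bis(3-methylbut-2-enyl)chroman-4-ol F3. Dess–Martin oxidation as in step 10 should give racemic 5,7-bis(methoxymethoxy)-2-[7-(methoxymethoxy)-2,2-dimethyl-2H-chromen-6-yl]-6,8-bis(3-methylbut-2-enyl)chroman-4-one F4. Preparative HPLC on a chiral stationary phase then separates 15 from its enantiomer, and step 11 follows.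

Step 1. The degree and site of alkylation may be poorly controlled: mono-alkylation, a third alkylation with loss of aromaticity, and O-alkylation. The fallback sets out from 2 and comes back at 4, so that 3 and step 2 are bypassed. Commercial phloroglucinol is converted (NaH, MOMCl, DMF) into 1,3,5-tris(methoxymethoxy)benzene F5. Directed ortho-lithiation between two MOM-oxy groups (n-BuLi, THF, 0 °C) and alkylation with 2 (CuBr·SMe2, 10 mol%) should give 1,3,5-tris(methoxymethoxy)-2-(3-methylbut-2-enyl)benzene F6. A second round should give 1,3,5-tris(methoxymethoxy)-2,4-bis(3-methylbut-2-enyl)benzene F7. A third lithiation quenched with DMF should give 2,4,6-tris(methoxymethoxy)-3,5-bis(3-methylbut-2-enyl)benzaldehyde F8. One MOM ether ortho to the formyl group is then removed (dilute HCl, MeOH, 0 °C) to reach 4; the phenol set free first chelates the carbonyl and slows loss of the second ortho MOM group.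

Step 9. The C4 cation may lose a proton to a flav-3-ene or be captured by the 2'-MOM ether oxygen with loss of that group, and MOM ethers may erode on long exposure to acid. The fallback sets out from 13 and comes back at 15 without passing through 14. DDQ in CH2Cl2/pH 7 buffer at 0 °C should abstract hydride from C4–H of the electron-rich benzylic methyl ether, and water should convert the resulting O-methyl oxocarbenium ion into the ketone. This oxidative ether cleavage replaces both the solvolysis and the separate oxidation; no new compound is made (F0).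

Further compounds
F1 | step 7 | 6-ethenyl-7-(methoxymethoxy)-2,2-dimethyl-2H-chromene | C=Cc1cc2c(cc1OCOC)OC(C)(C)C=C2
F2 | step 7 | racemic 4-methoxy-5,7-bis(methoxymethoxy)-2-[7-(methoxymethoxy)-2,2-dimethyl-2H-chromen-6-yl]-6,8-bis(3-methylbut-2-enyl)chromane | CC(C)=CCc1c(OCOC)c(CC=C(C)C)c2c(c1OCOC)C(OC)CC(c1cc3c(cc1OCOC)OC(C)(C)C=C3)O2
F3 | step 7 | racemic 5,7-bis(methoxymethoxy)-2-[7-(methoxymethoxy)-2,2-dimethyl-2H-chromen-6-yl]-6,8-bis(3-methylbut-2-enyl)chroman-4-ol | CC(C)=CCc1c(OCOC)c(CC=C(C)C)c2c(c1OCOC)C(O)CC(c1cc3c(cc1OCOC)OC(C)(C)C=C3)O2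
F4 | step 7 | racemic 5,7-bis(methoxymethoxy)-2-[7-(methoxymethoxy)-2,2-dimethyl-2H-chromen-6-yl]-6,8-bis(3-methylbut-2-enyl)chroman-4-one | CC(C)=CCc1c(OCOC)c(CC=C(C)C)c2c(c1OCOC)C(=O)CC(c1cc3c(cc1OCOC)OC(C)(C)C=C3)O2
F5 | step 1 | 1,3,5-tris(methoxymethoxy)benzene | COCOc1cc(OCOC)cc(OCOC)c1
F6 | step 1 | 1,3,5-tris(methoxymethoxy)-2-(3-methylbut-2-enyl)benzene | COCOc1cc(OCOC)c(CC=C(C)C)c(OCOC)c1
F7 | step 1 | 1,3,5-tris(methoxymethoxy)-2,4-bis(3-methylbut-2-enyl)benzene | COCOc1cc(OCOC)c(CC=C(C)C)c(OCOC)c1CC=C(C)C
F8 | step 1 | 2,4,6-tris(methoxymethoxy)-3,5-bis(3-methylbut-2-enyl)benzaldehyde | O=Cc1c(OCOC)c(CC=C(C)C)c(OCOC)c(CC=C(C)C)c1OCOC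
F0 | step 9 | none | none
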